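## Structural features

Ring A carbons are labelled a1 (C–CH3), a2 (CH), a3 and a4 (the two tropolone carbons bearing O), a5 (CH), a6 (C–O of the pyran) and a7 (C–C4); ring D carries the same labels with primes.

- The target has two identically substituted tropolone rings (A and D). Each is fused through a6/a7 (a6'/a7') to a dihydropyran (rings B and C) made of O, C2, C3, C4 (O, C2', C3', C4').
- The two bicycles are joined C2 to C2' by an (E,E)-buta-1,3-diene, so C2 and C2' are allylic, ether-bearing stereocentres.
- C2 (R) and C3 (R, methyl-bearing) are neighbours and trans in ring B. C2' (R) is an isolated centre, because C3' is a CH2.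
- Fragile groups: the tropolones are acidic, chelating and electrophilic at the ring. The C2–O and C2'–O bonds are dienyl ethers of a vinylogous acid, so they can ionise in acid and can be opened by hydroxide at a6/a6'.
- There are two real difficulties. The first is access to a fully substituted tropolone whose three ring oxygens (a3, a4, a6) react as one ambident system. The second is control of C2' relative to the distant C2/C3 pair, which no substrate control can relay across the diene.
- The key step uses the fact that C3–C4 and C3'–C4' each join a tropolonylmethyl carbon to a carbon α to C2 or C2'. At the ketone level of C2/C2', the chain C3(CH3)–C2–(CH=CH)2–C2'–C3' is nona-3,5-diene-2,7-dione, which can be alkylated at both α-carbons by one electrophile.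

## Logic of the disconnections

**20 ⇒ 19.** The two acyl groups on the tropolone oxygens are put back. Free tropolones are acidic and chelating, and once deprotonated they are no longer electrophilic, so they stay masked to the end. The forward step must cleave the esters faster than hydroxide attacks a6/a6'.

**19 ⇒ 18.** O–a6 and O–a6' are cut. Cutting this bond, and not C2–O, keeps the oxygen on C2/C2', so their configuration is fixed before ring closure and cannot be lost in it. Both pyrans disappear. The forward step needs a leaving group on a6/a6' and an alkoxide that closes 6-exo faster than it does anything else.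

**18 ⇒ 17.** C2–H and C2'–H are removed (carbinol to ketone). Two stereocentres go, and C3 and C3' become α-carbons of carbonyl groups. One catalyst must then deliver hydride 1,2 to the same face of two different dienyl ketones without touching C3.

**17 ⇒ 16.** Both C=O groups are exchanged for C=N–N(auxiliary). The forward hydrolysis must not epimerise C3.

**16 ⇒ 8 + two 14.** C3–C4 and C3'–C4' are cut. Both join a CH2 on a7/a7' to a carbon α to C=N, and the arms are identical, so one electrophile serves both ends and the core shrinks to nine carbons. This is the largest simplification (two C–C bonds, C3 set). Each aza-enolate must react once, at carbon, with CH2Br and not with the ring or the ester, under auxiliary control.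

**8 ⇒ 6 + two 7.** The C=N bonds are cut; the auxiliary is commercial.

**6 ⇒ 3 + 4 (through 5), and 3 ⇒ 1 + 2.** The two diene C=C bonds are cut in turn, each as aldehyde plus stabilised phosphorus reagent. The masked glyoxal 1 lets the ethyl-ketone and methyl-ketone ends enter one after the other. Both alkenes must be E, and 5 must be used without isolation.

**14 ⇒ 13 ⇒ 12 ⇒ 11.** The a6–Br and CH2–Br bonds go back to C–O, CH2OH goes back to CHO, and the ester goes back to the free tropolone. The forward steps must pick out the tropolone oxygen for acylation and the a6 oxygen for replacement by bromide.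

**11 ⇒ 9 (through 10).** Ring bonds a4–a5 and a5–a6 are traded for the C3–CH3 and C2–C3 bonds of a benzene: a5 becomes the C3 methyl of 9 and the a4 oxygen is removed. The arene is commercial and carries every carbon. The forward step is a hydroxylative dearomatisation followed by a one-carbon ring expansion.

## Other disconnections considered

**Alternative 1:** The cut is a7–a6 and a4–a5, which takes ring A and ring B back to the tethered precursor A2. In the forward step, base-induced elimination from A2 gives a 3-oxidopyrylium that adds across its own ynol ether to the bridged adduct A1.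
- In its favour: the seven-membered ring is built from a non-tropolone precursor, and the a6 oxygen is placed by construction. On that regiochemical point it is better than the chosen plan, which must select a6 in an ambident system (steps 5 and 7). C2 and C3 are set in an acyclic chain before any tropone exists, and no strong base meets a tropone.
- Against it here: A1 is only one half. A second, different sequence is needed for rings D/C, and the halves must then be joined at the diene. Opening the bridge needs ionisation at a7. Ynol ethers are thermally fragile at the temperatures such cycloadditions usually need.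
- Comparison: mechanistically, the cycloaddition class is established, but ynol ethers as the two-carbon partner are little explored, so the risk is comparable to the double alkylation. On step economy the chosen plan is well ahead, since two arms go on in one flask.

**Alternative 2:** The cut is C2–C3. The precursor A4 carries the a6 oxygen as an ether to the acyl pyrazole α-carbon and an (E)-propenyl group on a7. In the forward step, Cu(OTf)2 (divalent copper), a bis(oxazoline) and an amine enolise A4, and C2 adds to C3 to close ring B as A3.
- In its favour: C2 and C3 are set together, catalytically and under mild conditions that a tropone tolerates. For the C2/C3 pair this is equal or better than the chosen plan, which needs an auxiliary plus a later ketone reduction.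
- Against it here: the acceptor is activated only through the tropone π-system, and this extended conjugate addition has no close precedent. A4 still requires O-alkylation of a6 in the same ambident system. The D/C half has no methyl and needs its own variant. C2 in A3 is α to both C=O and O and is epimerisable while the diene is built.
- Comparison: step economy is worse (two halves plus a union), and mechanistic certainty is lower than for an SN2 alkylation.

**Alternative 3:** The cut is C4–a7 and C4'–a7'. In the forward step, 9-BBN hydroborates the isopropenyl and vinyl ends of A6, and both alkylboranes couple with bromotropone A7 under PdCl2(dppf)/Cs2CO3 to give A5. C3 arises in the hydroboration under control of C2.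
- In its favour: it is two-directional, so it is equal to the chosen plan in convergence and step count. It is better in chemoselectivity, because a palladium-mediated coupling does not expose the tropone to a strongly basic carbanion. A7 needs no CH2X group, and C2/C2' are set before the coupling.
- Against it here: A6 needs two carbinol centres on a tetraene with different ends. 9-BBN must leave the internal diene alone. C3 rests on substrate control. A7 still needs the three-oxygen tropolone, with two O-methyl groups in defined positions. Ring closure then has to displace methoxide from a6.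
- Comparison: the structural simplification is the same as in the chosen plan. The risk moves from the alkylation to the synthesis of A6 and A7.

Key step: step 8

Remarks on the chemistry (corrections and assumptions):
- 2,4-Dihydroxy-3,6-dimethylbenzaldehyde (9) is a benzene (C9H10O3), not a tropolone; the tropolone aldehyde 11 (C9H8O4) is reached from it only by the oxidative one-carbon ring expansion of step 4.
- The tropolone is masked as a pivalate and not as a methyl ether: O-alkylation of this unsymmetrical tropolone would give two regioisomeric ethers, whereas an acyl group shifts rapidly between the two tropolone oxygens, so one compound results (drawn with the ester on the a3 oxygen); it is removed at the end by ester hydrolysis and not by vinylogous-ether hydrolysis.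
- The ring leaving group is bromide and not chloride, so that one reagent makes both C–Br bonds of the electrophile.
- Assumptions: TropB and TropC are used as recombinant enzymes on their native substrate; 10 is drawn as the R enantiomer, which is immaterial because its stereocentre is lost; the C=N geometry of the hydrazones is left open because it is lost on deprotonation.

## Route

Step 1
Reactants: 1 2,2-dimethoxyacetaldehyde (60% aqueous solution); 2 diethyl (2-oxobutyl)phosphonate
Product: 3 (E)-6,6-dimethoxyhex-4-en-3-one
Conditions: K2CO3, H2O/THF, 0 °C → rt
Reagents that add atoms: none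
Why: Horner–Wadsworth–Emmons olefination; the β-keto phosphonate anion adds to the unhindered aldehyde and gives the E enone, and the acetal is inert to carbonate.

Step 2
Reactants: 3 (E)-6,6-dimethoxyhex-4-en-3-one; 4 1-(triphenyl-λ5-phosphanylidene)propan-2-one
Product: 6 (3E,5E)-nona-3,5-diene-2,7-dione, via (E)-4-oxohex-2-enal 5 (not isolated)
Conditions: TFA/H2O, CH2Cl2, 0 °C; aq. NaHCO3 wash, dry; then 4, CH2Cl2, 0 °C → rt
Reagents that add atoms: none
Why: Acetal hydrolysis frees the reactive aldehyde 5, which is trapped at once by the neutral stabilised ylide in an E-selective Wittig reaction at the aldehyde and not the ketone.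

Step 3
Reactants: 6 (3E,5E)-nona-3,5-diene-2,7-dione; 7 RAMP, (R)-1-amino-2-(methoxymethyl)pyrrolidine (2.2 equiv)
Product: 8 bis(RAMP hydrazone) of (3E,5E)-nona-3,5-diene-2,7-dione
Conditions: p-TsOH (cat.), cyclohexane, reflux, Dean–Stark
Reagents that add atoms: none
Why: Hydrazone formation at both ketones, driven by removal of water; conjugate addition of the amine is reversible and cannot go on to a pyrazoline.

Step 4
Reactants: 9 2,4-dihydroxy-3,6-dimethylbenzaldehyde
Product: 11 stipitaldehyde (5-formyl-2,6-dihydroxy-4-methyltropone), via dienone 10 (not isolated)
Conditions: TropB, NADP+ (cat.), D-glucose, glucose dehydrogenase, air, phosphate buffer pH 8, 30 °C; then TropC, FeSO4 (divalent iron, cat.), 2-oxoglutarate, sodium ascorbate, air, 30 °C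
Reagents that add atoms: dioxygen, O=O
Why: Biocatalytic oxidative ring expansion known for this substrate: the flavin monooxygenase hydroxylates C3 and dearomatises the ring to 10; the 2-oxoglutarate-dependent non-heme iron enzyme then abstracts hydrogen from the C3 methyl, whose carbon is inserted between C2 and C3 by a radical 1,2-shift to give the tropolone.

Step 5
Reactants: 11 stipitaldehyde
Product: 12 5-formyl-6-hydroxy-4-methyl-2-(pivaloyloxy)tropone
Conditions: t-BuCOCl (1.05 equiv), Et3N (1.1 equiv), CH2Cl2, −40 → 0 °C
Reagents that add atoms: pivaloyl chloride, CC(C)(C)C(=O)Cl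
Why: O-Acylation of the tropolonate; the a6 hydroxyl is hydrogen-bonded to and flanked by the aldehyde, so the hindered acid chloride should take a tropolone oxygen, and the fast acyl shift between the two tropolone oxygens makes the site immaterial.

Step 6
Reactants: 12 5-formyl-6-hydroxy-4-methyl-2-(pivaloyloxy)tropone
Product: 13 6-hydroxy-5-(hydroxymethyl)-4-methyl-2-(pivaloyloxy)tropone
Conditions: NaBH(OAc)3, AcOH, THF, 0 °C → rt
Reagents that add atoms: none
Why: Aldehyde-selective acyloxyborohydride reduction assisted by the neighbouring acidic OH; the tropone carbonyl and the active ester are not reduced, and the acyl group cannot reach the a6 oxygen or the new hydroxyl intramolecularly.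

Step 7
Reactants: 13 6-hydroxy-5-(hydroxymethyl)-4-methyl-2-(pivaloyloxy)tropone
Product: 14 6-bromo-5-(bromomethyl)-4-methyl-2-(pivaloyloxy)tropone
Conditions: PBr3 (1.1 equiv), pyridine (2 equiv), CH2Cl2, −40 °C → rt
Reagents that add atoms: phosphorus tribromide, BrP(Br)Br
Why: PBr3 should esterify the primary alcohol and then close onto the only oxygen within reach, the a6 oxygen, as a six-membered cyclic bromophosphite (as with salicyl alcohols); bromide then opens the benzylic C–O bond by SN2 and displaces the phosphorus leaving group from a6 by addition–elimination (vinylogous acid to vinylogous acid bromide), which places the ring bromide on a6 and not on a3 or a4.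

Step 8
Reactants: 8 bis(RAMP hydrazone) of (3E,5E)-nona-3,5-diene-2,7-dione; 14 6-bromo-5-(bromomethyl)-4-methyl-2-(pivaloyloxy)tropone (2.1 equiv)
Product: 16 (3R)-doubly alkylated bis(RAMP hydrazone), via dilithio bis(aza-enolate) 15 (not isolated)
Conditions: LiN(iPr)2 (2.05 equiv), THF, 0 °C; cool to −100 °C; 14 in THF; −100 → −78 °C; pH 7 buffer
Reagents that add atoms: none
Why: Two equivalents of LiN(iPr)2 remove one proton from each saturated α-carbon of 8 (the CH2 of the ethyl side and the CH3 of the methyl side; the other α-positions are vinylic), giving the bis(lithium aza-enolate) 15. Each aza-enolate should adopt the usual E(C=C), Z(C–N) geometry with lithium held between the amide nitrogen and the methoxymethyl oxygen. C-Alkylation by SN2 at the primary CH2Br of 14 then forms C3–C4 and C3'–C4'; the closest known reaction is the SAMP/RAMP-hydrazone α-alkylation of ethyl ketones with benzylic halides, run here at two sites in one flask. No ring is closed. C3 is set by the RAMP auxiliary, whose chelate blocks one face; by analogy with the SAMP hydrazone of pentan-3-one, which gives the S ketone with the same substituent ranking, RAMP should give 3R, and the methyl side gives a CH2 and no stereocentre. The step needs SN2 at CH2Br to outrun addition to the tropone ring, addition–elimination at the ring C–Br and attack at the ester; this is secured by the low temperature, the high SN2 reactivity of the bromomethyl group, the hindered pivaloyl group and the absence of excess amide base. α- over γ-alkylation follows from the site of deprotonation, and double alkylation is driven by complete dianion formation and a slight excess of 14.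

Step 9
Reactants: 16 (3R)-doubly alkylated bis(RAMP hydrazone)
Product: 17 (2R,4E,6E)-2-methyl-1,10-bis[6-bromo-4-methyl-2-(pivaloyloxy)tropon-5-yl]deca-4,6-diene-3,8-dione
Conditions: sat. aq. (CO2H)2, Et2O, rt
Reagents that add atoms: water, O
Why: Two-phase acidic hydrolysis of the hydrazones, the standard cleavage that does not epimerise an α-stereocentre; the auxiliary passes into the water layer as its oxalate, and ester and ring bromide are stable to cold aqueous acid.

Step 10
Reactants: 17 (2R,4E,6E)-diketone
Product: 18 (2R,3R,4E,6E,8R)-2-methyl-1,10-bis[6-bromo-4-methyl-2-(pivaloyloxy)tropon-5-yl]deca-4,6-diene-3,8-diol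
Conditions: (S)-2-methyl-CBS-oxazaborolidine (0.4 equiv), catecholborane (3 equiv), toluene/CH2Cl2, −78 °C
Reagents that add atoms: none
Why: Corey–Bakshi–Shibata reduction; with the dienyl group as the large substituent, as in other enones, the (S)-catalyst should give the R carbinol at C2 and C2' (decane C3 and C8) by 1,2-hydride delivery. At C2 the Felkin–Anh preference of the 3R centre points the same way (2,3-anti), and the non-basic conditions leave C3 untouched.

Step 11
Reactants: 18 (2R,3R,4E,6E,8R)-diol
Product: 19 bis(pivalate) of the target (rings B and C closed)
Conditions: KN(SiMe3)2 (2.1 equiv), THF (0.005 M), −78 → 0 °C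
Reagents that add atoms: none
Why: Intramolecular oxa-Michael addition–elimination of each alkoxide at the bromine-bearing a6/a6' (6-exo-trig) closes rings B and C; the C2–O and C2'–O bonds are not broken, so both configurations are retained and the 2,3-trans relation follows from the anti diol. Dilution and low temperature favour ring closure over attack on the hindered ester.

Step 12
Reactants: 19 bis(pivalate) of the target
Product: 20 target, CNP0332980.1 (2R,3R,2'R)
Conditions: LiOH (5 equiv), THF/H2O, 0 °C; then dil. HCl to pH 4
Reagents that add atoms: none
Why: Saponification of the two tropolone esters (active esters), which should be much faster than hydroxide attack at the vinylogous ester carbons a6/a6'; attack at the acyl carbon or at the tropone carbon both end in the tropolone.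

## Compound list

1 | 2,2-dimethoxyacetaldehyde | COC(OC)C=O | starting material
2 | diethyl (2-oxobutyl)phosphonate | CCC(=O)CP(=O)(OCC)OCC | starting material
3 | (E)-6,6-dimethoxyhex-4-en-3-one | CCC(=O)/C=C/C(OC)OC | intermediate
4 | 1-(triphenyl-λ5-phosphanylidene)propan-2-one | CC(=O)C=P(c1ccccc1)(c1ccccc1)c1ccccc1 | starting material
5 | (E)-4-oxohex-2-enal | CCC(=O)/C=C/C=O | intermediate (not isolated)
6 | (3E,5E)-nona-3,5-diene-2,7-dione | CCC(=O)/C=C/C=C/C(C)=O | intermediate
7 | RAMP, (R)-1-amino-2-(methoxymethyl)pyrrolidine | COC[C@H]1CCCN1N | starting material
8 | bis(RAMP hydrazone) of (3E,5E)-nona-3,5-diene-2,7-dione | CCC(=NN1CCC[C@@H]1COC)/C=C/C=C/C(C)=NN1CCC[C@@H]1COC | intermediate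
9 | 2,4-dihydroxy-3,6-dimethylbenzaldehyde | Cc1cc(O)c(C)c(O)c1C=O | starting material
10 | (5R)-4,5-dihydroxy-2,5-dimethyl-6-oxocyclohexa-1,3-diene-1-carbaldehyde | O=CC1=C(C)C=C(O)[C@@](C)(O)C1=O | intermediate (not isolated)
11 | stipitaldehyde, 5-formyl-2,6-dihydroxy-4-methyltropone | CC1=C(C=O)C(O)=CC(=O)C(O)=C1 | intermediate
12 | 5-formyl-6-hydroxy-4-methyl-2-(pivaloyloxy)tropone | CC1=C(C=O)C(O)=CC(=O)C(OC(=O)C(C)(C)C)=C1 | intermediate
13 | 6-hydroxy-5-(hydroxymethyl)-4-methyl-2-(pivaloyloxy)tropone | CC1=C(CO)C(O)=CC(=O)C(OC(=O)C(C)(C)C)=C1 | intermediate
14 | 6-bromo-5-(bromomethyl)-4-methyl-2-(pivaloyloxy)tropone | CC1=C(CBr)C(Br)=CC(=O)C(OC(=O)C(C)(C)C)=C1 | intermediate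
15 | dilithio bis(aza-enolate) of 8 | C/C=C(/N([Li])N1CCC[C@@H]1COC)\C=C\C=C\C(=C)N([Li])N1CCC[C@@H]1COC | intermediate (not isolated)
16 | bis(RAMP hydrazone) of 17 (3R at the new centre) | CC(C)(C)C(=O)OC1=CC(C)=C(C[C@@H](C)C(=NN2CCC[C@@H]2COC)/C=C/C=C/C(=NN2CCC[C@@H]2COC)CCC2=C(C)C=C(OC(=O)C(C)(C)C)C(=O)C=C2Br)C(Br)=CC1=O | intermediate
17 | (2R,4E,6E)-2-methyl-1,10-bis[6-bromo-4-methyl-2-(pivaloyloxy)tropon-5-yl]deca-4,6-diene-3,8-dione | CC(C)(C)C(=O)OC1=CC(C)=C(C[C@@H](C)C(=O)/C=C/C=C/C(=O)CCC2=C(C)C=C(OC(=O)C(C)(C)C)C(=O)C=C2Br)C(Br)=CC1=O | intermediate
18 | (2R,3R,4E,6E,8R)-2-methyl-1,10-bis[6-bromo-4-methyl-2-(pivaloyloxy)tropon-5-yl]deca-4,6-diene-3,8-diol | CC(C)(C)C(=O)OC1=CC(C)=C(C[C@@H](C)[C@@H](O)/C=C/C=C/[C@H](O)CCC2=C(C)C=C(OC(=O)C(C)(C)C)C(=O)C=C2Br)C(Br)=CC1=O | intermediate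
19 | bis(pivalate) of the target (both tropolone oxygens as 2,2-dimethylpropanoates; 2R,3R,2'R) | CC1=C2C[C@@H](C)[C@H](/C=C/C=C/[C@H]3CCC4=C(C)C=C(OC(=O)C(C)(C)C)C(=O)C=C4O3)OC2=CC(=O)C(OC(=O)C(C)(C)C)=C1 | intermediate
20 | CNP0332980.1 (2R,3R,2'R) | Cc1cc(=O)c(O)cc2c1C[C@@H](C)[C@H](/C=C/C=C/[C@H]1CCc3c(C)cc(=O)c(O)cc3O1)O2 | target

## Step count and least certain steps

Total: 12 steps. Longest linear sequence: 9 steps (steps 4 to 12, from 9).

**Step 8 (key step).** What may go wrong: the aza-enolates may attack the tropone ring, the ring C–Br or the ester instead of the CH2Br; proton transfer from the ring methyl may quench them; the second alkylation may stall, because the mono-alkylated species carries an aza-enolate beside an electrophilic tropone. Fallback: each arm is put on a separate, monofunctional carbanion and the halves are joined by olefination. It sets out from 3 and comes back at 17.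
- 3 is condensed with 7 to the RAMP hydrazone of (E)-6,6-dimethoxyhex-4-en-3-one F1.
- F1 is deprotonated with one equivalent of LiN(iPr)2 and alkylated with one equivalent of 14 to the 3R-alkylated hydrazone acetal F2.
- Aqueous oxalic acid, then TFA/H2O, gives the keto aldehyde (2E,5R)-5-methyl-4-oxo-6-[6-bromo-4-methyl-2-(pivaloyloxy)tropon-5-yl]hex-2-enal F3.
- Separately, ylide 4 is deprotonated at its methyl group (LiN(iPr)2, THF, −78 °C) and alkylated with 14 to the arm-bearing ylide F4.
- Wittig reaction of F3 with F4 in CH2Cl2 gives 17.

**Step 7.** What may go wrong: bromide may be delivered to a4 or a3 instead of a6, because the hydroxytropone is an ambident vinylogous acid and the acyl group is mobile; benzylic bromination may also outrun ring closure onto phosphorus. Fallback: the a6 oxygen is fixed in an isolable ring before any bromide is introduced. It sets out from 13 and comes back at 14.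
- 1,1'-Sulfonyldiimidazole and base convert 13 into the cyclic sulfate F5; only the a6 oxygen and the CH2O can span this six-membered ring.
- LiBr opens F5 at the benzylic carbon to the lithium 5-(bromomethyl)tropon-6-yl sulfate F6.
- Excess LiBr in warm acetonitrile replaces the sulfate on a6 by addition–elimination and gives 14.

**Step 5.** What may go wrong: acylation at the a6 oxygen or double acylation, since both hydroxyls are acidic. Fallback: the a6 oxygen is tied up before acylation. It sets out from 11 and comes back at 13.
- NaBH4 reduces 11 to the triol 2,6-dihydroxy-5-(hydroxymethyl)-4-methyltropone F7.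
- 2,2-Dimethoxypropane and PPTS tie the a6 oxygen and the CH2OH into the acetonide F8, leaving only the tropolone OH.
- Pivaloylation gives the acetonide pivalate F9.
- Aqueous acetic acid removes the acetonide and gives 13.

**Step 10.** What may go wrong: poor facial selectivity at C2, where the dienyl group competes with a branched alkyl group for the role of the large substituent; conjugate reduction; complexation or reduction at the tropone. Fallback: stereocontrol is moved from the oxazaborolidine to an enzyme. A panel of ketoreductases (NADPH with glucose recycling, buffer/DMSO) is screened for an R-selective enzyme that reduces both ketones. It sets out from 17 and comes back at 18 and makes no new compound.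

## Further compounds

F1 | step 8 | RAMP hydrazone of (E)-6,6-dimethoxyhex-4-en-3-one | CCC(=NN1CCC[C@@H]1COC)/C=C/C(OC)OC
F2 | step 8 | 3R-alkylated hydrazone acetal | CC(C)(C)C(=O)OC1=CC(C)=C(C[C@@H](C)C(=NN2CCC[C@@H]2COC)/C=C/C(OC)OC)C(Br)=CC1=O
F3 | step 8 | (2E,5R)-5-methyl-4-oxo-6-[6-bromo-4-methyl-2-(pivaloyloxy)tropon-5-yl]hex-2-enal | CC(C)(C)C(=O)OC1=CC(C)=C(C[C@@H](C)C(=O)/C=C/C=O)C(Br)=CC1=O
F4 | step 8 | 4-[6-bromo-4-methyl-2-(pivaloyloxy)tropon-5-yl]-1-(triphenyl-λ5-phosphanylidene)butan-2-one | CC(C)(C)C(=O)OC1=CC(C)=C(CCC(=O)C=P(c2ccccc2)(c2ccccc2)c2ccccc2)C(Br)=CC1=O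
F5 | step 7 | cyclic sulfate of 13 (a6 oxygen and CH2O bridged by SO2) | CC1=C2COS(=O)(=O)OC2=CC(=O)C(OC(=O)C(C)(C)C)=C1
F6 | step 7 | lithium 5-(bromomethyl)-4-methyl-2-(pivaloyloxy)tropon-6-yl sulfate | CC1=C(CBr)C(OS(=O)(=O)[O-])=CC(=O)C(OC(=O)C(C)(C)C)=C1.[Li+]
F7 | step 5 | 2,6-dihydroxy-5-(hydroxymethyl)-4-methyltropone | CC1=C(CO)C(O)=CC(=O)C(O)=C1
F8 | step 5 | acetonide of F7 (a6 oxygen and CH2O) | CC1=C2COC(C)(C)OC2=CC(=O)C(O)=C1
F9 | step 5 | acetonide pivalate | CC1=C2COC(C)(C)OC2=CC(=O)C(OC(=O)C(C)(C)C)=C1
F0 | step 10 | none | none
A1 | alternative 1 | oxygen-bridged [5+2] cycloadduct holding rings A and B | O=C1C=C(C)[C@]23O[C@H]1C=C2O[C@@H](CO[Si](C)(C)C(C)(C)C)[C@H](C)C3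
A2 | alternative 1 | 6-acetoxy-5-methyl-2H-pyran-3(6H)-one with the ynol ether tether on C6 | CC(=O)OC1(C[C@@H](C)[C@H](CO[Si](C)(C)C(C)(C)C)OC#C)OCC(=O)C=C1C
A3 | alternative 2 | ring A–B acyl pyrazole (trans-2,3) | CC1=CC(=O)C(OC)=CC2=C1C[C@@H](C)[C@H](C(=O)n1nc(C)cc1C)O2
A4 | alternative 2 | α-tropolonyloxy acyl pyrazole with (E)-propenyl on a7 | C/C=C/C1=C(OCC(=O)n2nc(C)cc2C)C=C(OC)C(=O)C=C1C
A5 | alternative 3 | doubly coupled bis(silyl ether) | COC1=CC(C)=C(C[C@@H](C)[C@@H](O[Si](C)(C)C(C)(C)C)/C=C/C=C/[C@H](O[Si](C)(C)C(C)(C)C)CCC2=C(C)C=C(OC)C(=O)C=C2OC)C(OC)=CC1=O
A6 | alternative 3 | tetraene bis(silyl ether) | C=C(C)[C@@H](O[Si](C)(C)C(C)(C)C)/C=C/C=C/[C@H](O[Si](C)(C)C(C)(C)C)C=C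
A7 | alternative 3 | 5-bromo-2,6-dimethoxy-4-methyltropone | COC1=CC(C)=C(Br)C(OC)=CC1=O
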